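**Retrosynthetic overview**

1. The chain is numbered C1 (benzylic CH2) to C15 (carbinol carbon). After silyl removal the C3–C4 bond is cut into fragment 1, the 1-aryl-but-2-yne 7, and fragment 2, the bromomethyl ketone 25, which already holds C5=O, the 6Z enone, C11 (R) and the C12–C15 hydroxy-enone.
2. Enabling feature: C4 is a CH2 between the C5 carbonyl and the C2=C3 alkene, and C3 carries only CH3 while C2 carries H. This is an α-keto carbon on the methyl end of a formal but-2-yne, so syn H–Zr addition (Zr to C3) and nickel-catalysed coupling with the α-bromoketone give the bond, the 2E geometry and the unconjugated β,γ-enone in one base-free operation.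
3. Fragment 2: C11 by Evans allylation; C7–C8 by B-alkyl Suzuki coupling with (Z)-4-iodopent-3-en-2-one (sets 6Z); the C5 ketone is parked as a 2-silyloxydiene while C12–C13 is made from a Weinreb amide and an (E)-alkenyllithium; NBS then turns the silyloxydiene into the C4 bromide.
4. Fragment 1: C–H borylation/oxidation of 1-bromo-2-methoxy-3-methylbenzene para to OMe, silylation, copper-catalysed propargylation.
5. Rings: the benzene ring is the only ring and is bought intact; no ring is formed in the route.

Key step: step 13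

Assumption: 1-bromo-2-methoxy-3-methylbenzene, pent-3-yn-2-one and (4S)-4-benzyl-3-propanoyl-1,3-oxazolidin-2-one are taken as purchasable, and the silyl ethers on the phenol and the tertiary alcohol are the only protecting groups needed.

**Route**

Step 1
Reactants: 1 1-bromo-2-methoxy-3-methylbenzene
Product: 3 3-bromo-4-methoxy-5-methylphenol, via arylboronic ester 2 (not isolated)
Conditions: [Ir(OMe)(cod)]2 (1.5 mol%), 4,4′-di-tert-butyl-2,2′-bipyridine (3 mol%), B2pin2, THF, 80 °C; then KHSO5 (as 2KHSO5·KHSO4·K2SO4), acetone/H2O, rt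
Reagents that add atoms: bis(pinacolato)diboron, CC1(C)OB(OC1(C)C)B1OC(C)(C)C(C)(C)O1 (boron of 2 only); potassium peroxymonosulfate, [K+].[O-]S(=O)(=O)OO (phenol oxygen)
Why: Iridium-catalysed C–H borylation is sterically controlled and should take the only C–H bond of 1 without an ortho substituent (para to OMe), and oxidation of the C–B bond then gives the phenol (one-pot borylation–oxidation).

Step 2
Reactants: 3 3-bromo-4-methoxy-5-methylphenol
Product: 4 (3-bromo-4-methoxy-5-methylphenoxy)(tert-butyl)dimethylsilane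
Conditions: t-BuMe2SiCl, imidazole, DMF, rt
Reagents that add atoms: tert-butyldimethylsilyl chloride, CC(C)(C)[Si](C)(C)Cl
Why: Standard silylation of a phenol removes the acidic O–H before the organometallic steps.

Step 3
Reactants: 4 (3-bromo-4-methoxy-5-methylphenoxy)(tert-butyl)dimethylsilane; 5 1-bromobut-2-yne
Product: 7 {[3-(but-2-yn-1-yl)-4-methoxy-5-methylphenyl]oxy}(tert-butyl)dimethylsilane, via arylmagnesium bromide 6 (not isolated)
Conditions: Mg, THF, reflux; then CuBr·SMe2 (5 mol%), 5, −20 °C → rt
Reagents that add atoms: magnesium, [Mg] (metal of 6 only)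
Why: Copper-catalysed SN2 coupling of an aryl Grignard reagent with a primary propargylic bromide, in which the methyl cap on the alkyne disfavours the SN2′ (allene) pathway.

Step 4
Reactants: 8 pent-3-yn-2-one
Product: 9 (3Z)-4-iodopent-3-en-2-one
Conditions: NaI, AcOH, rt, dark
Reagents that add atoms: sodium iodide, [Na+].[I-]
Why: Conjugate hydroiodination of an ynone is an anti addition, so iodine should end up cis to the acetyl group (the Z β-iodoenone).

Step 5
Reactants: 10 2-methylbut-3-yn-2-ol
Product: 11 triethyl[(2-methylbut-3-yn-2-yl)oxy]silane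
Conditions: Et3SiCl, imidazole, DMAP (cat.), DMF, rt
Reagents that add atoms: chlorotriethylsilane, CC[Si](Cl)(CC)CC
Why: Silylation of the tertiary propargylic alcohol, so that neither the zirconium hydride nor the later alkenyllithium meets a free O–H.

Step 6
Reactants: 11 triethyl[(2-methylbut-3-yn-2-yl)oxy]silane
Product: 13 triethyl{[(3E)-4-iodo-2-methylbut-3-en-2-yl]oxy}silane, via alkenylzirconocene 12 (not isolated)
Conditions: Cp2Zr(H)Cl, THF, rt; then I2, 0 °C
Reagents that add atoms: chlorobis(cyclopentadienyl)zirconium hydride, [H][Zr](Cl)(C1C=CC=C1)C1C=CC=C1 (zirconium of 12 only); iodine, II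
Why: Hydrozirconation of a terminal alkyne is a syn addition with zirconium on the terminal carbon, and iodinolysis with retention gives the (E)-alkenyl iodide.

Step 7
Reactants: 14 (4S)-4-benzyl-3-propanoyl-1,3-oxazolidin-2-one; 15 3-iodoprop-1-ene (allyl iodide)
Product: 17 (4S)-4-benzyl-3-[(2R)-2-methylpent-4-enoyl]-1,3-oxazolidin-2-one, via sodium enolate 16 (not isolated)
Conditions: NaN(SiMe3)2, THF, −78 °C; then 15, −78 → −45 °C
Reagents that add atoms: sodium bis(trimethylsilyl)amide, C[Si](C)(C)[N-][Si](C)(C)C.[Na+] (sodium of 16 only)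
Why: Evans asymmetric alkylation: the chelated (Z)-sodium enolate is allylated on the face opposite the benzyl group, which sets the (R)-methyl stereocentre that becomes C11.

Step 8
Reactants: 17 (4S)-4-benzyl-3-[(2R)-2-methylpent-4-enoyl]-1,3-oxazolidin-2-one
Product: 18 (2R)-N-methoxy-N,2-dimethylpent-4-enamide
Conditions: MeNH(OMe)·HCl, AlMe3, CH2Cl2, −15 °C → rt
Reagents that add atoms: N,O-dimethylhydroxylamine hydrochloride, CNOC.Cl
Why: Aluminium amide transamination of an N-acyloxazolidinone cleaves the exocyclic acyl group to the Weinreb amide without touching the α-stereocentre.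

Step 9
Reactants: 18 (2R)-N-methoxy-N,2-dimethylpent-4-enamide; 9 (3Z)-4-iodopent-3-en-2-one
Product: 20 (2R,6Z)-N-methoxy-N,2,6-trimethyl-8-oxonon-6-enamide, via alkylborane 19 (not isolated)
Conditions: 9-BBN, THF, 0 °C → rt; then 9, PdCl2(dppf) (5 mol%), AsPh3, Cs2CO3, DMF/H2O, rt, dark
Reagents that add atoms: 9-borabicyclo[3.3.1]nonane, [H]B1C2CCCC1CCC2 (boron of 19 only)
Why: 9-BBN should hydroborate the terminal alkene at the end carbon without touching the amide, and the B-alkyl Suzuki–Miyaura coupling proceeds with retention at the alkenyl iodide, so the new C7–C8 bond stays cis to the acetyl group and the 6Z enone results directly.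

Step 10
Reactants: 20 (2R,6Z)-N-methoxy-N,2,6-trimethyl-8-oxonon-6-enamide
Product: 22 (2R,6Z)-8-[(tert-butyldimethylsilyl)oxy]-N-methoxy-N,2,6-trimethylnona-6,8-dienamide, via lithium enolate 21 (not isolated)
Conditions: LiN(i-Pr)2, THF, −78 °C; then t-BuMe2SiOTf, −78 °C
Reagents that add atoms: lithium diisopropylamide, CC(C)[N-]C(C)C.[Li+] (lithium of 21 only); tert-butyldimethylsilyl trifluoromethanesulfonate, CC(C)(C)[Si](C)(C)OS(=O)(=O)C(F)(F)F
Why: Kinetic deprotonation of a β,β-disubstituted methyl enone at −78 °C occurs at the α′-methyl group (the tertiary α-hydrogen of the Weinreb amide is far less acidic), and O-silylation of the cross-conjugated enolate gives a 2-silyloxydiene that masks the C5 ketone and marks C4.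

Step 11
Reactants: 22 (2R,6Z)-8-[(tert-butyldimethylsilyl)oxy]-N-methoxy-N,2,6-trimethylnona-6,8-dienamide; 13 triethyl{[(3E)-4-iodo-2-methylbut-3-en-2-yl]oxy}silane
Product: 24 (3E,6R,10Z)-12-[(tert-butyldimethylsilyl)oxy]-2,6,10-trimethyl-2-[(triethylsilyl)oxy]trideca-3,10,12-trien-5-one, via alkenyllithium 23 (not isolated)
Conditions: 13, t-BuLi (2 equiv), Et2O, −78 °C; then 22, THF, −78 → −40 °C; aq NH4Cl
Reagents that add atoms: tert-butyllithium, [Li]C(C)(C)C (lithium of 23 only)
Why: Iodine–lithium exchange is stereoretentive and the (E)-alkenyllithium adds once to the Weinreb amide, whose chelate releases the (E)-enone only on quench, while a tert-butyldimethylsilyl enol ether is inert to organolithiums at −78 °C.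

Step 12
Reactants: 24 (3E,6R,10Z)-12-[(tert-butyldimethylsilyl)oxy]-2,6,10-trimethyl-2-[(triethylsilyl)oxy]trideca-3,10,12-trien-5-one
Product: 25 (3Z,8R,10E)-1-bromo-4,8,12-trimethyl-12-[(triethylsilyl)oxy]trideca-3,10-diene-2,9-dione
Conditions: NBS, NaHCO3, THF, −78 → 0 °C, dark
Reagents that add atoms: N-bromosuccinimide, BrN1C(=O)CCC1=O
Why: Electrophilic bromination of a silyl enol ether takes place at the terminal carbon of the 2-silyloxydiene (the only position that gives an oxygen-stabilised cation) and regenerates the C5 ketone as its bromomethyl derivative under neutral conditions that leave the 6Z alkene and C11 alone.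

Step 13
Reactants: 7 {[3-(but-2-yn-1-yl)-4-methoxy-5-methylphenyl]oxy}(tert-butyl)dimethylsilane; 25 (3Z,8R,10E)-1-bromo-4,8,12-trimethyl-12-[(triethylsilyl)oxy]trideca-3,10-diene-2,9-dione
Product: 27 (2E,6Z,11R,13E)-1-{5-[(tert-butyldimethylsilyl)oxy]-2-methoxy-3-methylphenyl}-3,7,11,15-tetramethyl-15-[(triethylsilyl)oxy]hexadeca-2,6,13-triene-5,12-dione, via alkenylzirconocene 26 (not isolated)
Conditions: 7 (1.5 equiv), Cp2Zr(H)Cl (1.7 equiv), THF, rt, then acetone (0.25 equiv) to destroy residual Zr–H; then 25, NiCl2·glyme (5 mol%), 2,2′-isopropylidenebis(4-phenyl-2-oxazoline) (6 mol%), DME/THF, 10 °C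
Reagents that add atoms: chlorobis(cyclopentadienyl)zirconium hydride, [H][Zr](Cl)(C1C=CC=C1)C1C=CC=C1 (zirconium of 26 only)
Why: Cp2Zr(H)Cl adds H and Zr syn across the alkyne of 7 and, after equilibration with a slight excess of hydride, the metal should sit on the less hindered, methyl-bearing carbon C3, so that 26 already has C1 and the C3 methyl group cis as the 2E alkene requires. A low-valent nickel/bis(oxazoline) catalyst abstracts bromine from 25 to give the C4 α-keto radical, which is captured by the alkenylnickel species formed by transmetalation from zirconium, and reductive elimination forms C3–C4 with retention of the alkene geometry. The closest known reaction type is the nickel-catalysed cross-coupling of α-bromoketones with alkenylzirconocenes made by hydrozirconation, which gives β,γ-unsaturated ketones without migration of the double bond. No ring is closed and no new stereocentre is formed; the only new stereo-element, the 2E alkene, is fixed by the syn hydrometalation and the stereoretentive coupling. The step needs regioselectivity (Zr on C3, not C2), secured by the size difference between CH3 and the ortho-disubstituted benzyl group, and chemoselectivity for the C–Br bond over the two enones, secured by fast halogen abstraction and by the hindered β-carbons of both enones (one β,β-disubstituted, one next to a quaternary carbon). Because no base is present, the doubly activated C4 methylene, the 6Z enone and the C11 stereocentre should survive.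

Step 14
Reactants: 27 (2E,6Z,11R,13E)-1-{5-[(tert-butyldimethylsilyl)oxy]-2-methoxy-3-methylphenyl}-3,7,11,15-tetramethyl-15-[(triethylsilyl)oxy]hexadeca-2,6,13-triene-5,12-dione
Product: 28 (2E,6Z,11R,13E)-15-hydroxy-1-(5-hydroxy-2-methoxy-3-methylphenyl)-3,7,11,15-tetramethylhexadeca-2,6,13-triene-5,12-dione
Conditions: HF·pyridine, pyridine, THF, 0 °C → rt
Reagents that add atoms: none
Why: Fluoride-mediated silyl ether cleavage removes the aryl and the tertiary silyl group in one operation, and the pyridine-buffered medium should neither move the C2=C3 alkene into conjugation nor epimerise C11.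

**Compound list**

1 | 1-bromo-2-methoxy-3-methylbenzene | COc1c(C)cccc1Br | starting material
2 | 2-(3-bromo-4-methoxy-5-methylphenyl)-4,4,5,5-tetramethyl-1,3,2-dioxaborolane | COc1c(C)cc(cc1Br)B1OC(C)(C)C(C)(C)O1 | intermediate (not isolated)
3 | 3-bromo-4-methoxy-5-methylphenol | COc1c(C)cc(O)cc1Br | intermediate
4 | (3-bromo-4-methoxy-5-methylphenoxy)(tert-butyl)dimethylsilane | COc1c(C)cc(O[Si](C)(C)C(C)(C)C)cc1Br | intermediate
5 | 1-bromobut-2-yne | CC#CCBr | starting material
6 | {5-[(tert-butyldimethylsilyl)oxy]-2-methoxy-3-methylphenyl}magnesium bromide | COc1c(C)cc(O[Si](C)(C)C(C)(C)C)cc1[Mg]Br | intermediate (not isolated)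
7 | {[3-(but-2-yn-1-yl)-4-methoxy-5-methylphenyl]oxy}(tert-butyl)dimethylsilane | CC#CCc1cc(O[Si](C)(C)C(C)(C)C)cc(C)c1OC | intermediate
8 | pent-3-yn-2-one | CC#CC(C)=O | starting material
9 | (3Z)-4-iodopent-3-en-2-one | CC(=O)/C=C(\I)C | intermediate
10 | 2-methylbut-3-yn-2-ol | CC(C)(O)C#C | starting material
11 | triethyl[(2-methylbut-3-yn-2-yl)oxy]silane | CC[Si](CC)(CC)OC(C)(C)C#C | intermediate
12 | chlorobis(cyclopentadienyl)[(1E)-3-methyl-3-(triethylsilyloxy)but-1-en-1-yl]zirconium (cyclopentadienyl rings drawn σ-bonded) | CC[Si](CC)(CC)OC(C)(C)/C=C/[Zr](Cl)(C1C=CC=C1)C1C=CC=C1 | intermediate (not isolated)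
13 | triethyl{[(3E)-4-iodo-2-methylbut-3-en-2-yl]oxy}silane | CC[Si](CC)(CC)OC(C)(C)/C=C/I | intermediate
14 | (4S)-4-benzyl-3-propanoyl-1,3-oxazolidin-2-one | CCC(=O)N1[C@@H](Cc2ccccc2)COC1=O | starting material
15 | 3-iodoprop-1-ene (allyl iodide) | C=CCI | starting material
16 | sodium (Z)-enolate of 14 | [Na+].C/C=C(\[O-])N1[C@@H](Cc2ccccc2)COC1=O | intermediate (not isolated)
17 | (4S)-4-benzyl-3-[(2R)-2-methylpent-4-enoyl]-1,3-oxazolidin-2-one | C=CC[C@@H](C)C(=O)N1[C@@H](Cc2ccccc2)COC1=O | intermediate
18 | (2R)-N-methoxy-N,2-dimethylpent-4-enamide | C=CC[C@@H](C)C(=O)N(C)OC | intermediate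
19 | (2R)-5-(9-borabicyclo[3.3.1]nonan-9-yl)-N-methoxy-N,2-dimethylpentanamide | CON(C)C(=O)[C@H](C)CCCB1C2CCCC1CCC2 | intermediate (not isolated)
20 | (2R,6Z)-N-methoxy-N,2,6-trimethyl-8-oxonon-6-enamide | CC(=O)/C=C(/C)CCC[C@@H](C)C(=O)N(C)OC | intermediate
21 | lithium enolate of 20 (α′-methyl side) | [Li+].C=C([O-])/C=C(/C)CCC[C@@H](C)C(=O)N(C)OC | intermediate (not isolated)
22 | (2R,6Z)-8-[(tert-butyldimethylsilyl)oxy]-N-methoxy-N,2,6-trimethylnona-6,8-dienamide | C=C(O[Si](C)(C)C(C)(C)C)/C=C(/C)CCC[C@@H](C)C(=O)N(C)OC | intermediate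
23 | [(1E)-3-methyl-3-(triethylsilyloxy)but-1-en-1-yl]lithium | [Li]/C=C/C(C)(C)O[Si](CC)(CC)CC | intermediate (not isolated)
24 | (3E,6R,10Z)-12-[(tert-butyldimethylsilyl)oxy]-2,6,10-trimethyl-2-[(triethylsilyl)oxy]trideca-3,10,12-trien-5-one | C=C(O[Si](C)(C)C(C)(C)C)/C=C(/C)CCC[C@@H](C)C(=O)/C=C/C(C)(C)O[Si](CC)(CC)CC | intermediate
25 | (3Z,8R,10E)-1-bromo-4,8,12-trimethyl-12-[(triethylsilyl)oxy]trideca-3,10-diene-2,9-dione | BrCC(=O)/C=C(/C)CCC[C@@H](C)C(=O)/C=C/C(C)(C)O[Si](CC)(CC)CC | intermediate
26 | chlorobis(cyclopentadienyl){(2E)-4-[5-(tert-butyldimethylsilyloxy)-2-methoxy-3-methylphenyl]but-2-en-2-yl}zirconium (cyclopentadienyl rings drawn σ-bonded) | COc1c(C)cc(O[Si](C)(C)C(C)(C)C)cc1C/C=C(\C)[Zr](Cl)(C1C=CC=C1)C1C=CC=C1 | intermediate (not isolated)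
27 | (2E,6Z,11R,13E)-1-{5-[(tert-butyldimethylsilyl)oxy]-2-methoxy-3-methylphenyl}-3,7,11,15-tetramethyl-15-[(triethylsilyl)oxy]hexadeca-2,6,13-triene-5,12-dione | COc1c(C)cc(O[Si](C)(C)C(C)(C)C)cc1C/C=C(\C)CC(=O)/C=C(/C)CCC[C@@H](C)C(=O)/C=C/C(C)(C)O[Si](CC)(CC)CC | intermediate
28 | (2E,6Z,11R,13E)-15-hydroxy-1-(5-hydroxy-2-methoxy-3-methylphenyl)-3,7,11,15-tetramethylhexadeca-2,6,13-triene-5,12-dione | COc1c(C)cc(O)cc1C/C=C(\C)CC(=O)/C=C(/C)CCC[C@@H](C)C(=O)/C=C/C(C)(C)O | target

**Step count and risks**

Total steps: 14. Longest linear sequence: 8 steps (steps 7 to 14).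

Steps most likely to fail:

Step 13. Zirconium may not equilibrate fully between C2 and C3. Transfer of the α-branched alkenyl group from zirconium to nickel may also be slow, so that reduction or homocoupling of the bromoketone, or nickel-promoted conjugate addition to an enone, takes over. The fallback reverses the polarity; it sets out from 7 and 24 and comes back at 27. Hydrozirconation of 7 as in step 13 followed by iodinolysis (I2, THF, 0 °C) should give tert-butyl{3-[(2E)-3-iodobut-2-en-1-yl]-4-methoxy-5-methylphenoxy}dimethylsilane F1, from which a minor regioisomer can be removed by chromatography. Silyl dienol ether 24 is converted in the flask by Bu3SnF into the tributylstannyl enolate F2, which is alkenylated by F1 under Pd(OAc)2/P(t-Bu)3 catalysis (toluene, 80 °C). This is the known palladium-catalysed α-alkenylation of tin enolates generated from silyl enol ethers, and it should give 27.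

Step 11. The alkenyllithium may attack silicon, or the silyl dienol ether may hydrolyse during the quench, so that the C5 mask and the C4 handle are lost; enolisation of the amide instead of addition is also possible. The fallback sets out from 22 and 13 and comes back at 24. Reduction of 22 with i-Bu2AlH (THF, −78 °C) should give (2R,6Z)-8-[(tert-butyldimethylsilyl)oxy]-2,6-dimethylnona-6,8-dienal F3. Coupling of F3 with 13 under Nozaki–Hiyama–Kishi conditions (CrCl2, NiCl2 cat., DMSO/THF), which are non-basic and aldehyde-selective, should give (3E,6R,10Z)-12-[(tert-butyldimethylsilyl)oxy]-2,6,10-trimethyl-2-[(triethylsilyl)oxy]trideca-3,10,12-trien-5-ol F4 as both C5 epimers. Oxidation with Dess–Martin periodinane/NaHCO3 then gives 24.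

Step 9. The aqueous base may hydrolyse the β-iodoenone or isomerise it from Z to E before the alkyl group is transferred from boron, or the alkylborane may be protodeboronated. The fallback sets out from 18 and 9 and comes back at 20. Compound 18 is hydroborated to 19 as before and iodinated (I2, NaOMe, MeOH) to (2R)-5-iodo-N-methoxy-N,2-dimethylpentanamide F5. Zinc insertion (Zn dust, LiCl, THF) gives {(4R)-5-[methoxy(methyl)amino]-4-methyl-5-oxopentyl}zinc iodide F6, which is coupled with 9 in a base-free Negishi reaction (Pd(PPh3)4, THF, rt) that also proceeds with retention at the alkenyl iodide, to give 20.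

**Further compounds**

F1 | step 13 | tert-butyl{3-[(2E)-3-iodobut-2-en-1-yl]-4-methoxy-5-methylphenoxy}dimethylsilane | COc1c(C)cc(O[Si](C)(C)C(C)(C)C)cc1C/C=C(\C)I
F2 | step 13 | tributyl{[(3Z,8R,10E)-4,8,12-trimethyl-9-oxo-12-(triethylsilyloxy)trideca-1,3,10-trien-2-yl]oxy}stannane | C=C(O[Sn](CCCC)(CCCC)CCCC)/C=C(/C)CCC[C@@H](C)C(=O)/C=C/C(C)(C)O[Si](CC)(CC)CC
F3 | step 11 | (2R,6Z)-8-[(tert-butyldimethylsilyl)oxy]-2,6-dimethylnona-6,8-dienal | C=C(O[Si](C)(C)C(C)(C)C)/C=C(/C)CCC[C@@H](C)C=O
F4 | step 11 | (3E,6R,10Z)-12-[(tert-butyldimethylsilyl)oxy]-2,6,10-trimethyl-2-[(triethylsilyl)oxy]trideca-3,10,12-trien-5-ol (both C5 epimers) | C=C(O[Si](C)(C)C(C)(C)C)/C=C(/C)CCC[C@@H](C)C(O)/C=C/C(C)(C)O[Si](CC)(CC)CC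
F5 | step 9 | (2R)-5-iodo-N-methoxy-N,2-dimethylpentanamide | CON(C)C(=O)[C@H](C)CCCI
F6 | step 9 | {(4R)-5-[methoxy(methyl)amino]-4-methyl-5-oxopentyl}zinc iodide | CON(C)C(=O)[C@H](C)CCC[Zn]I
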